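The earlier runs and the new flask come from a simulation from invented constants.

| flask | left-handed substrate | right-handed substrate | partner | catalyst | added ligand | remark | time |
|---|---|---|---|---|---|---|---|
| south-west | 0.70 M | 0.70 M | 2.1 M | 1 mM | 0.68 mM | run made earlier |  |
| north | 0.70 M | 0.70 M | 2.1 M | 1.8 mM | 0.68 mM | run made earlier |  |
| south | 0.70 M | 0.70 M | 2.1 M | 3 mM | 0.68 mM | run made earlier |  |
| winter | 0.70 M | 0.70 M | 2.10 M | 0.98 mM | 0.68 mM |  | 4.0 min |
| noon | 0.70 M | 0.70 M | 2.10 M | 4.0 mM | 0.68 mM |  | 4.0 min |

| run | time / min | right-handed substrate / % | left-handed substrate / % |
|---|---|---|---|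
| south-west | 0.250 | 46.0 | 42.8 |
| south-west | 0.417 | 45.7 | 38.5 |
| south-west | 0.833 | 42.7 | 33.7 |
| south-west | 1.33 | 40.0 | 30.9 |
| south-west | 3.00 | 36.0 | 23.9 |
| north | 0.500 | 40.7 | 29.2 |
| north | 1.00 | 35.4 | 22.5 |
| north | 1.50 | 32.6 | 18.8 |
| north | 2.50 | 28.8 | 13.7 |
| north | 3.00 | 27.9 | 12.7 |
| south | 0.250 | 39.9 | 28.2 |
| south | 0.417 | 35.1 | 22.1 |
| south | 0.833 | 29.6 | 14.6 |
| south | 1.33 | 24.4 | 10.9 |
| south | 3.00 | 19.4 | 5.2 |

(readings scatter by 0.5 percentage points)

- catalyst is single-handed; left-handed substrate and right-handed substrate are mirror images of each other, charged as a racemate, each of them at the stated concentration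
- what may be going on: partner + catalyst + left-handed substrate -> catalyst + left-handed product; partner + catalyst + right-handed substrate -> catalyst + right-handed product; catalyst + added ligand <-> idle complex; 2 partner -> self-condensation product
- an excess is the difference of the two amounts in percent of their sum
- an excess is below zero if the other one leads

* the winner by excess of right-handed substrate over left-handed substrate among what is left of the two; "neither" if no more than 2 percentage points parts them (winter / noon / neither)
* excess of right-handed substrate over left-handed substrate among what is left of the two at the end, winter
* excess of right-handed substrate over left-handed substrate among what is left of the two at the end, noon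

- At 4.0 min, the time of reading, the excess depends on two fractions of each substrate's own charge that are still left, f for left-handed and g for right-handed.
- I carry the selectivity factor s, the ratio ln f / ln g. Both substrates meet the same catalyst and partner, so their curves should share one clock, and g is f raised to the power one over s.
- The last readings give 2.25 in south-west, 2.35 in north and 2.39 in south. I replace them by their mean, 2.33.
- At fixed s, a tie needs nearly equal f in winter and noon. South-west, almost winter's charge, reads f = 0.478 at its last reading, which with s gives 20.8 %.
- South reads f = 0.104 at its last reading, which with s gives 56.9 %, and noon has more catalyst than south and runs 1.00 min longer than that reading.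
- For a tie, winter's f has to reach noon's, which I expect at or below 0.104. Taking winter near 0.478 at that time, it has 1.00 min left for this, yet the south-west readings went from 0.618 to 0.478 over the 1.67 min before the last one.
- Taking the extreme values of s instead of the mean moves south's excess by 2.1 percentage points, against a gap of 36 points and a margin of 2 points. I commit to noon.
- The forecast, from a “nearly constant ratio of log rates”, says noon, with 22.4 % for winter and 74 % for noon.

- The flask gives noon, with 22.2 % in winter and 72.5 % in noon. At the asked time winter has less of its partner left, 8.6 %, than of its left-handed substrate, 46 %, each of its own charge. Noon's f of 4.2 % with s gives 71.9 %.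

    partner + catalyst + left-handed substrate → catalyst + left-handed product (k = 9.91 /M²/s)
    partner + catalyst + right-handed substrate → catalyst + right-handed product (k = 4.15 /M²/s)
    catalyst + added ligand ⇌ idle complex, settled at all times (K = 2300 /M)
    2 partner → self-condensation product (k = 0.00579 /M/s)
- The neighbour of winter with 5.9 × 10⁻⁴ M of catalyst stands at f = 64 % at the asked time, where s gives 12.7 %. The computed excess there is 12.8 %.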